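**Late readings.** Late in the eta and theta runs, past the first minutes, I read what fraction of the starting material present is lost per minute.

| setting | eta | theta | flask |
|---|---|---|---|
| starting material | 0.15 M (in portions, 2) | 0.33 M (in portions, 2) | 0.22 M (in portions, 2) |
| gas phase | 24 mM (held) | 24 mM (held) | 24 mM (held) |
| remark | run made earlier; portions every 30 min | run made earlier; portions every 30 min | the portions of starting material follow each other after 30 min, the first at the start |
| time |  |  | 1.0 h |

- eta (time / min: target / %, starting material / %): 8.00: 2.8, 47.0; 15.0: 5.7, 43.2; 20.0: 8.6, 40.4; 30.0: 12.3, 36.3; 40.0: 20.4, 76.9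
- theta (time / min: target / %, starting material / %): 3.00: 0, 49.2; 5.00: 1.8, 48.7; 10.0: 3.0, 45.8; 20.0: 7.8, 41.4; 40.0: 17.8, 78.5

(scatter of a reading: 0.3 percentage points)

* amount of target in percent of the starting material charged, at 12 min, 30 min and 1.0 h

- at the start none of the gas phase is in solution

**The order.** In the eta run starting material falls from 47.0 % at 8.00 min to 36.3 % at 30.0 min, which gives 0.0117 min⁻¹. In the theta run it falls from 48.7 % at 5.00 min to 41.4 % at 20.0 min, which gives 0.0108 min⁻¹. These two differ by a factor of 1.08, less than the factor of 2.20 between the charges. I therefore take the loss as pseudo-first-order: its rate follows the starting material, while I assume the concentration of dissolved gas stays nearly level.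

**The carried rate.** Their mean, 0.0113 min⁻¹, is my fractional loss rate, the fraction of the starting material present that is lost per minute. As a test, I carry it across the second portion of the eta run: 36.3 % plus the new portion becomes 77.1 % at 40.0 min, and the reading is 76.9 %.

**My reckoning.** None of the gas is in solution at the start, and the first eta reading puts the delay before starting material is lost at this rate at 2.73 min. The target found per unit of starting material lost at 40.0 min averages 85.6 % over the two runs. For the new flask I reckon 36.8 % of the charge as starting material just before the second portion and 61.8 % at 1.0 h. That gives target of 4.25 %, 11.3 % and 32.7 %.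

**The forecast.** The forecast, from “a first-order loss of starting material”, gives 4.3 %, 11.6 % and 33 %.

**The result.** The flask gives 4.56 %, 11.8 % and 31.9 % of target.

    starting material + dissolved gas ⇌ target (K = 280 L mol⁻¹, k = 0.00790 L mol⁻¹ s⁻¹)
    gas phase ⇌ dissolved gas, rate k2*(csat - [dissolved gas]) (kL = 0.00630 s⁻¹)
    starting material → side product (k = 2.20 × 10⁻⁵ s⁻¹)

**Gas balance.** At 1.00 h the flask makes dissolved gas 1.03 times as fast as it uses it, each step taken net, and dissolved gas stands at 0.0206 M against 24 mM at saturation. Between the second portion and 1.0 h, starting material in this flask goes from 86.5 % to 63.4 % of the charge, a fractional loss rate of 0.0104 min⁻¹.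

The readings stem from a simulated flask for an exercise, noise included.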